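**Retrosynthetic overview**
Rings: A = dibromopyrrole, B = six-membered lactam, C = pyrrolidine, D = imidazolidinone. C6 = aminal CH, C10 = tetrasubstituted aminal carbon.
Enabling feature: the lactam N sits at the B/C fusion, bonded to the ring-B C=O, to C10 and to the end CH2 of the three-carbon arm on C10. Removing this one N contracts B to a cyclopentanone B′ (2,3-dihydropyrrolizin-1-one, C10 = α-carbon) and opens C to a 3-azidopropyl arm, which is a δ-azido ketone.
Key disconnection: intramolecular Schmidt N-insertion. C10 migrates from C=O to N with retention, so B′ → B and ring C form together in the last ring-forming event.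
Without that N, C10 is no longer an electrophilic aminal carbon but an amino-acid α-carbon. L-Serine supplies C=O, C10, C6 and one urea N; the arm enters by enolate alkylation (self-regeneration of stereocentres) and the pyrrole by C-acylation.
Ring order: A (bought) → D (urea NH2 onto the C6 aldehyde) → B′ (pyrrole N onto the C6 N-acyliminium ion, sets C6) → B and C (step 9).

Key step: step 9

Remark: the target SMILES is read as 6S,10R (H-6 and the C10–CH2 bond cis on ring D). Changes of the C10 descriptor along the route come from CIP ranking only.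

Step 1
Reactants: 1 L-serine benzyl ester hydrochloride; 2 pivalaldehyde
Product: 4 cis-N-Boc-2-tert-butyloxazolidine benzyl ester (2R and 4S), via N–H oxazolidine 3 (not isolated)
Conditions: Et3N, pentane, reflux, Dean–Stark; then Boc2O, THF, rt
Reagents that add atoms: di-tert-butyl dicarbonate, CC(C)(C)OC(=O)OC(=O)OC(C)(C)C
Why: The amino alcohol and the aldehyde give an equilibrating N,O-acetal, and N-acylation should trap the cis isomer (tBu and ester on one face), so the serine stereocentre is copied into acetal carbon C2 (first half of self-regeneration of stereocentres).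

Step 2
Reactants: 4 cis-N-Boc-2-tert-butyloxazolidine benzyl ester; 5 1-chloro-3-iodopropane
Product: 7 C4-(3-chloropropyl)oxazolidine benzyl ester (2R and 4S), via lithium enolate 6 (not isolated)
Conditions: LDA (commercial solution, 1.1 equiv), THF–DMPU, −78 °C; 5 (3 equiv), −78 → −40 °C
Reagents that add atoms: none
Why: Deprotonation flattens C4, and the enolate should be alkylated (SN2 at the C–I end of 5) on the face anti to the C2 tert-butyl group, so the arm replaces the former H with overall retention and sets the future C10 (diastereoselective enolate alkylation, self-regeneration of stereocentres).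

Step 3
Reactants: 7 C4-(3-chloropropyl)oxazolidine benzyl ester
Product: 8 oxazolidine-4-carboxylic acid
Conditions: H2 (1 atm), 10% Pd/C, EtOAc, rt
Reagents that add atoms: none
Why: Neutral hydrogenolysis of the benzyl ester frees the hindered acid without base, so the primary chloride (no lactonisation), the Boc group and the N,O-acetal should all survive.

Step 4
Reactants: 8 oxazolidine-4-carboxylic acid; 9 pyrrole
Product: 11 pyrrol-2-yl ketone, via S-2-pyridyl thioester 10 (not isolated)
Conditions: 2,2′-dipyridyl disulfide, PPh3, toluene, rt; then pyrrol-1-ylmagnesium chloride (from 9 + MeMgCl, 4 equiv), toluene–THF, −78 °C; aq NH4Cl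
Reagents that add atoms: 2,2′-dipyridyl disulfide, c1ccc(nc1)SSc1ccccn1 (its pyridylthio group is carried only by 10)
Why: Redox thioesterification, followed by C2-selective acylation of the ambident pyrrolylmagnesium halide by the chelating 2-pyridyl thioester (known 2-ketopyrrole synthesis from acids); the product is held as its N-magnesio vinylogous amide, which prevents a second addition, and the quaternary centre cannot enolise.

Step 5
Reactants: 11 pyrrol-2-yl ketone
Product: 12 dibromopyrrol-2-yl ketone
Conditions: NBS (2.05 equiv), THF, −78 °C → rt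
Reagents that add atoms: N-bromosuccinimide, O=C1CCC(=O)N1Br
Why: Electrophilic aromatic bromination of a 2-acylpyrrole takes C4 and then the free α-position C5, and NBS is neutral enough for the Boc group and the N,O-acetal.

Step 6
Reactants: 12 dibromopyrrol-2-yl ketone
Product: 14 ureido alcohol (S), via amino alcohol trifluoroacetate 13 (not isolated)
Conditions: TFA–H2O 9:1, 0 °C → rt, evaporate; KOCN, THF–H2O–AcOH (pH 5–6), 40 °C
Reagents that add atoms: potassium cyanate, [K+].[O-]C#N
Why: Acid removes the Boc group and hydrolyses the N,O-acetal, and the freed α-tertiary amine adds to isocyanic acid formed from cyanate (N-carbamoylation of an amine salt) in preference to the hydroxyl group; the quaternary centre cannot epimerise.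

Step 7
Reactants: 14 ureido alcohol
Product: 18 tricyclic chloro ketone A–B′–D (6S and 10S), via ureido aldehyde 15 (not isolated), via cyclic hemiaminal 16 (not isolated), via N-acyliminium ion 17 (not isolated)
Conditions: IBX (1.1 equiv), DMSO, rt; extractive work-up; TFA–CH2Cl2 1:4, 0 °C → rt
Reagents that add atoms: none
Why: IBX oxidises the primary alcohol, the urea NH2 traps aldehyde 15 as hemiaminal 16 (ring D, 5-exo-trig), and acid converts both C6 epimers into the same planar ion 17, which the pyrrole N–H on the C10 acyl group can reach only from its own face (5-exo-trig α-ureidoalkylation, the N-closure known for phakellin-type cyclisations in TFA), so C6 is set cis to the acyl group by C10 alone.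

Step 8
Reactants: 18 tricyclic chloro ketone
Product: 19 tricyclic azido ketone (6S and 10S)
Conditions: NaN3 (2 equiv), DMF, 65 °C
Reagents that add atoms: sodium azide, [Na+].[N-]=[N+]=[N-]
Why: SN2 displacement of the primary chloride by azide, whose low basicity leaves the N–H groups, the aminal and the non-enolisable ketone untouched.

Step 9
Reactants: 19 tricyclic azido ketone
Product: 21 dibromophakellstatin (6S and 10R), via aminodiazonium ion 20 (not isolated)
Conditions: TfOH (3 equiv), (CF3)2CHOH–CH2Cl2, 0 °C → rt; aq NaHCO3
Reagents that add atoms: none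
Why: The acid activates the ring-B′ ketone, the alkylated azide nitrogen of the arm adds to it (6-exo-trig, on the face that carries the arm, away from ring D) to give aminodiazonium ion 20, and the C(OH)–C10 ring bond, antiperiplanar to the equatorial N–N2+ bond, shifts from carbon to nitrogen as N2 leaves, after which loss of H+ gives lactam 21. The closest known reaction type is the intramolecular Schmidt reaction of alkyl azides with ketones, the standard nitrogen insertion for 2-(3-azidopropyl)cycloalkanones, including α-quaternary and aryl-fused ones. Mode of closure: the temporary six-membered azidohydrin ring contracts through the 1,2-shift to pyrrolidine C (new N–C10 bond) while cyclopentanone B′ takes up the same nitrogen and becomes six-membered lactam B, so one atom insertion supplies the lactam N, both of its new C–N bonds, two rings and the tetrasubstituted N,N-aminal. No new stereocentre arises: the shift is suprafacial and C10 migrates with retention (S → R is a CIP change only), and even a stepwise fragmentation to a C10 N-acyliminium ion and the tethered amide could reclose only cis to the untouched C6. The selectivity needed is migration of C10 rather than pyrrole C2, and it is secured by the antiperiplanar geometry in 20, by the higher migratory aptitude of a nitrogen-bearing fully substituted carbon over a pyrrole carbon depleted by two bromines, and by the strain of the alternative, a bridged twisted amide. The ketone must react in preference to the C6 aminal, which is helped by the low basicity of the two aminal nitrogens and by the fact that any opening there is degenerate, since the tethered pyrrole N recloses.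

**Compound list**
1 | L-serine benzyl ester hydrochloride (S) | Cl.N[C@@H](CO)C(=O)OCc1ccccc1 | starting material
2 | pivalaldehyde | CC(C)(C)C=O | starting material
3 | benzyl (4S)-2-tert-butyl-1,3-oxazolidine-4-carboxylate (N–H, C2 epimers in equilibrium) | N1C(C(C)(C)C)OC[C@H]1C(=O)OCc2ccccc2 | intermediate
4 | 4-benzyl 3-tert-butyl (2R,4S)-2-tert-butyl-1,3-oxazolidine-3,4-dicarboxylate (tBu and CO2Bn cis) | CC(C)(C)OC(=O)N1[C@@H](C(C)(C)C)OC[C@H]1C(=O)OCc2ccccc2 | intermediate
5 | 1-chloro-3-iodopropane | ClCCCI | starting material
6 | lithium ester enolate of 4 (C4 planar, C2 unchanged) | CC(C)(C)OC(=O)N1[C@@H](C(C)(C)C)OCC1=C([O-])OCc2ccccc2.[Li+] | intermediate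
7 | 4-benzyl 3-tert-butyl (2R,4S)-2-tert-butyl-4-(3-chloropropyl)-1,3-oxazolidine-3,4-dicarboxylate (arm trans to tBu) | CC(C)(C)OC(=O)N1[C@@H](C(C)(C)C)OC[C@@]1(CCCCl)C(=O)OCc2ccccc2 | intermediate
8 | (2R,4S)-3-(tert-butoxycarbonyl)-2-tert-butyl-4-(3-chloropropyl)-1,3-oxazolidine-4-carboxylic acid | CC(C)(C)OC(=O)N1[C@@H](C(C)(C)C)OC[C@@]1(CCCCl)C(=O)O | intermediate
9 | 1H-pyrrole | c1cc[nH]c1 | starting material
10 | S-(pyridin-2-yl) thioester of 8 (2R,4S) | CC(C)(C)OC(=O)N1[C@@H](C(C)(C)C)OC[C@@]1(CCCCl)C(=O)Sc2ccccn2 | intermediate
11 | tert-butyl (2R,4S)-2-tert-butyl-4-(3-chloropropyl)-4-(1H-pyrrole-2-carbonyl)-1,3-oxazolidine-3-carboxylate | CC(C)(C)OC(=O)N1[C@@H](C(C)(C)C)OC[C@@]1(CCCCl)C(=O)c2ccc[nH]2 | intermediate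
12 | tert-butyl (2R,4S)-2-tert-butyl-4-(3-chloropropyl)-4-(4,5-dibromo-1H-pyrrole-2-carbonyl)-1,3-oxazolidine-3-carboxylate | CC(C)(C)OC(=O)N1[C@@H](C(C)(C)C)OC[C@@]1(CCCCl)C(=O)c2cc(Br)c(Br)[nH]2 | intermediate
13 | (2S)-2-amino-5-chloro-1-(4,5-dibromo-1H-pyrrol-2-yl)-2-(hydroxymethyl)pentan-1-one trifluoroacetate | N[C@](CO)(CCCCl)C(=O)c1cc(Br)c(Br)[nH]1.OC(=O)C(F)(F)F | intermediate
14 | 1-[(2S)-5-chloro-1-(4,5-dibromo-1H-pyrrol-2-yl)-2-(hydroxymethyl)-1-oxopentan-2-yl]urea | NC(=O)N[C@](CO)(CCCCl)C(=O)c1cc(Br)c(Br)[nH]1 | intermediate
15 | 1-[(2S)-5-chloro-1-(4,5-dibromo-1H-pyrrol-2-yl)-2-formyl-1-oxopentan-2-yl]urea | NC(=O)N[C@](C=O)(CCCCl)C(=O)c1cc(Br)c(Br)[nH]1 | intermediate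
16 | (4S)-4-(3-chloropropyl)-4-(4,5-dibromo-1H-pyrrole-2-carbonyl)-5-hydroxyimidazolidin-2-one (C5 epimers) | O=C1NC(O)[C@@](CCCCl)(C(=O)c2cc(Br)c(Br)[nH]2)N1 | intermediate
17 | cyclic N-acyliminium ion from 16 (C6 planar, C10 unchanged) | O=C1N[C@](CCCCl)(C(=O)c2cc(Br)c(Br)[nH]2)C=[NH+]1 | intermediate
18 | tricyclic chloro ketone (6S,10S): imidazolidin-2-one cis-fused to 5,6-dibromo-2,3-dihydro-1H-pyrrolizin-1-one; pyrrolizinone C2 (= C10) bears the 3-chloropropyl arm and one urea N, C3 (= C6) bears H and the other urea N | O=C1N[C@H]2n3c(cc(Br)c3Br)C(=O)[C@@]2(CCCCl)N1 | intermediate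
19 | tricyclic azido ketone (6S,10S): as 18 with a 3-azidopropyl arm | O=C1N[C@H]2n3c(cc(Br)c3Br)C(=O)[C@@]2(CCCN=[N+]=[N-])N1 | intermediate
20 | aminodiazonium ion (protonated cyclic azidohydrin of 19; carbinol centre transient) | O=C1N[C@H]2n3c(cc(Br)c3Br)C4(O)N([N+]#N)CCC[C@]24N1 | intermediate
21 | dibromophakellstatin (6S,10R) | O=C1N[C@H]2n3c(cc(Br)c3Br)C(=O)N3CCC[C@]23N1 | target

**Step count:** 9 steps in total. Longest linear sequence: 9 steps (1 → 21).

**Steps most likely to fail**

1. Step 9. The azide may add too slowly to the vinylogous-amide carbonyl. Strong acid may open the C6 aminal so that the azide is consumed there, or the pyrrole carbon may migrate instead of C10.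
Fallback (sets out from 18, returns at 21): the nitrogen is inserted as an external atom and the pyrrolidine is then closed by N-alkylation. Chloro ketone 18 is oximated (NH2OH·HCl, pyridine, EtOH, reflux) to the (Z)-oxime F1, in which OH points to the pyrrole side and is anti to the bulky C10. F1 is sulfonylated (TsCl, pyridine) to the O-tosyl oxime F2. Warming F2 in aqueous dioxane brings about Beckmann rearrangement with migration of the anti C10; a fragmentation followed by Ritter recombination of the tethered nitrile and the C10 cation leads to the same product, the N–H lactam F3. Cs2CO3 in DMF then deprotonates the lactam N–H, which is more acidic than the urea N–H, and closes the pyrrolidine by 5-exo-tet displacement of chloride to give 21.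

2. Step 2. Ring-opening β-elimination of the serine enolate may outrun the slow SN2 reaction at an unactivated primary iodide.
Fallback (sets out from 4, returns at 7): the enolate is quenched with the much faster electrophile allyl bromide, with the same facial control, to give the C4-allyl oxazolidine F4. Hydroboration–oxidation (9-BBN, then NaBO3) gives the 3-hydroxypropyl oxazolidine F5, and an Appel reaction (PPh3, CCl4) converts F5 into 7.

3. Step 7. The hemiaminal may be over-oxidised to the hydantoin level, the cation may close through pyrrole C3 instead of N, or the urea may condense with the ketone under acid.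
Fallback (sets out from 14, returns at 18): the closure is switched from cationic to anionic. After IBX oxidation, hemiaminal 16 is isolated and acetylated (Ac2O, pyridine, DMAP) to the 5-acetoxyimidazolidinone F6. DBU in MeCN eliminates acetic acid to the neutral cyclic N-acylimine F7 and deprotonates the pyrrole, and the pyrrolide nitrogen, now the only strong nucleophile, adds to C6 from the face of the acyl group to give 18.

**Further compounds**
F1 | step 9 | (Z)-oxime of 18 (OH syn to pyrrole, anti to C10) | O=C1N[C@H]2n3c(cc(Br)c3Br)/C(=N\O)[C@@]2(CCCCl)N1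
F2 | step 9 | O-tosyl derivative of oxime F1 | O=C1N[C@H]2n3c(cc(Br)c3Br)/C(=N\OS(=O)(=O)c4ccc(C)cc4)[C@@]2(CCCCl)N1
F3 | step 9 | N–H lactam, rings A–B–D with the 3-chloropropyl arm on C10 (configuration as in 21) | O=C1N[C@H]2n3c(cc(Br)c3Br)C(=O)N[C@@]2(CCCCl)N1
F4 | step 2 | 4-benzyl 3-tert-butyl (2R,4S)-4-allyl-2-tert-butyl-1,3-oxazolidine-3,4-dicarboxylate | CC(C)(C)OC(=O)N1[C@@H](C(C)(C)C)OC[C@@]1(CC=C)C(=O)OCc2ccccc2
F5 | step 2 | 4-benzyl 3-tert-butyl (2R,4S)-2-tert-butyl-4-(3-hydroxypropyl)-1,3-oxazolidine-3,4-dicarboxylate | CC(C)(C)OC(=O)N1[C@@H](C(C)(C)C)OC[C@@]1(CCCO)C(=O)OCc2ccccc2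
F6 | step 7 | (4S)-5-acetoxy-4-(3-chloropropyl)-4-(4,5-dibromo-1H-pyrrole-2-carbonyl)imidazolidin-2-one (C5 epimers) | O=C1NC(OC(C)=O)[C@@](CCCCl)(C(=O)c2cc(Br)c(Br)[nH]2)N1
F7 | step 7 | neutral cyclic N-acylimine (C6=N), C10 as in 16 | O=C1N[C@](CCCCl)(C(=O)c2cc(Br)c(Br)[nH]2)C=N1
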